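**Assumption:** I read the SMILES as a carbonyl carbon plus 33 ring CH2 groups, that is 34 carbons in a 35-membered lactone (C34H66O2); it has no stereocentre, so there is no enantiomer to select.

## Retrosynthetic overview

1. Target 8 has one ring, closed last at the ester C–O bond by acceptorless dehydrogenative macrolactonisation of the symmetric diol 5; either end may become the carbonyl, so no differentiation of the ends is needed.
2. Diol 5 (C34) is cut into C11 + C12 + C11: two-directional copper-catalysed sp3–sp3 coupling of the di-Grignard reagent 2 with two molecules of 11-bromoundecan-1-ol 3, masked in the flask as alkoxide 4 (no protecting group).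
3. Di-Grignard reagent 2 comes from 1,12-dibromododecane 1 and magnesium.

## Route

Step 1
Reactants: 1 1,12-dibromododecane
Product: 2 1,12-bis(bromomagnesio)dodecane
Conditions: Mg turnings (4 equiv), I2 (cat.), THF, slow addition of 1 at 45 °C, then reflux 2 h; filtered from excess Mg, titrated, used as a THF solution (about 0.2 M)
Reagents that add atoms: magnesium, [Mg]
Why: Grignard reagent formation by insertion of zerovalent magnesium into both primary C–Br bonds, with slow addition to excess metal in dilute THF to suppress Wurtz coupling, and a 12-carbon tether that cannot cyclise or eliminate.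

Step 2
Reactants: 2 1,12-bis(bromomagnesio)dodecane; 3 11-bromoundecan-1-ol
Product: 5 tetratriacontane-1,34-diol, via chloromagnesium 11-bromoundecan-1-olate 4 (not isolated)
Conditions: 3 (2.3 equiv), MeMgCl (2.3 equiv), THF, −20 °C; then NMP (8 equiv), Li2CuCl4 (5 mol%), 2 (1.0 equiv) added over 2 h, 0 °C to rt, 12 h; 1 M HCl; recrystallised from hot toluene
Reagents that add atoms: none
Why: Copper-catalysed sp3–sp3 Grignard cross-coupling (Kochi-type, Li2CuCl4 with NMP as promoter) at both C–Mg ends, in which the hydroxyl is masked as its magnesium alkoxide and is inert to the organocopper intermediate, so displacement of the primary bromide gives the C11 + C12 + C11 = C34 chain; no stereocentre is formed.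

Step 3
Reactants: 5 tetratriacontane-1,34-diol
Product: 8 oxacyclopentatriacontan-2-one, via 34-hydroxytetratriacontanal 6 (not isolated), via oxacyclopentatriacontan-2-ol 7 (not isolated)
Conditions: RuH(CO)[2-(tBu2PCH)-6-(Et2NCH2)C5H3N] (10 mol%), toluene, reflux, 5 added as a hot 5 mM toluene solution over 24 h (final 1 mM), slow Ar stream, then 24 h
Reagents that add atoms: none
Why: Proposed new method: an acceptorless dehydrogenative macrolactonisation of a long-chain α,ω-diol, in which the dearomatised pincer hydride of divalent ruthenium dehydrogenates one CH2OH to aldehyde 6 by metal–ligand cooperation, the remote hydroxyl adds intramolecularly to give the 35-membered lactol 7, and a second dehydrogenation forms the ester C–O bond and the ring irreversibly; at 1 mM the effective molarity of a strain-free 35-membered closure (about 0.02–0.06 M) outcompetes intermolecular hemiacetal formation, and a slow argon stream rather than vacuum keeps aldehyde formation reversible so the hydroxy aldehyde is not drained to the dialdehyde; the closest known reactions are the intermolecular dehydrogenative coupling of primary alcohols to esters with this catalyst class and the dehydrogenative lactonisation of 1,4- and 1,5-diols, which to my knowledge have not been extended to macrocyclic ring sizes; the transient lactol carbon becomes the carbonyl, so no stereocentre remains.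

## Compound list

1 | 1,12-dibromododecane | BrCCCCCCCCCCCCBr | starting material
2 | 1,12-bis(bromomagnesio)dodecane, BrMg(CH2)12MgBr | Br[Mg]CCCCCCCCCCCC[Mg]Br | intermediate
3 | 11-bromoundecan-1-ol | OCCCCCCCCCCCBr | starting material
4 | chloromagnesium 11-bromoundecan-1-olate | Cl[Mg]OCCCCCCCCCCCBr | intermediate
5 | tetratriacontane-1,34-diol | OCCCCCCCCCCCCCCCCCCCCCCCCCCCCCCCCCCO | intermediate
6 | 34-hydroxytetratriacontanal | O=CCCCCCCCCCCCCCCCCCCCCCCCCCCCCCCCCCO | intermediate
7 | oxacyclopentatriacontan-2-ol (racemic, transient) | OC1CCCCCCCCCCCCCCCCCCCCCCCCCCCCCCCCCO1 | intermediate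
8 | oxacyclopentatriacontan-2-one (tetratriacontan-34-olide; achiral) | O=C1CCCCCCCCCCCCCCCCCCCCCCCCCCCCCCCCCO1 | target

## Step count and risks

Total step count: 3. Longest linear sequence: 3 (1 → 2 → 5 → 8).

**Most likely to fail: step 3 (the proposed new macrolactonisation).**
- Risks: linear oligoesters or the 70-membered diolide form if the stationary diol concentration is too high; the reaction stalls at hydroxy aldehyde 6 or the dialdehyde; the catalyst dies at sub-millimolar concentration through traces of air or water.
- Fallback (known chemistry only), from 5 back to 8: selective monobromination of diol 5 with 48% aqueous HBr in refluxing toluene (biphasic) gives 34-bromotetratriacontan-1-ol F1. Oxidation with TEMPO (cat.) and PhI(OAc)2 in CH2Cl2/H2O at 35 °C gives 34-bromotetratriacontanoic acid F2. Cesium carboxylate macrolactonisation (Cs2CO3, DMF, 80 °C, syringe-pump addition to at most 2 mM) then closes the ring by SN2 attack of the carboxylate on the primary bromide, giving 8.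

**Second: step 2 (double coupling with the unprotected alkoxide).**
- Risks: alkoxide 4 may gel in THF; coupling at only one end gives tricosan-1-ol after quench; halogen–magnesium exchange gives homologous diols that co-crystallise with 5.
- Fallback, from 1 back to 5: undec-10-yn-1-ol (C#CCCCCCCCCCO, 2.2 equiv) is doubly deprotonated with n-BuLi (4.4 equiv) in THF/DMPU at −40 °C and alkylated at both ends of dibromide 1 (warming to rt). This gives tetratriaconta-10,24-diyne-1,34-diol F3, which is more soluble than 5 and can be chromatographed. Hydrogenation (H2 1 atm, 10% Pd/C, THF/EtOAc, 50 °C) gives 5. This replaces the copper-catalysed sp3–sp3 coupling with acetylide SN2 chemistry and needs no di-Grignard reagent.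

**Third: step 1 (double magnesium insertion).**
- Risks: Wurtz oligomerisation and incomplete formation of the second C–Mg bond, which would carry C23 by-products into step 2.
- Fallback, from 3 back to 5 (polarity reversal with a protecting group): 3 is protected with 3,4-dihydro-2H-pyran and PPTS in CH2Cl2 to give 2-[(11-bromoundecyl)oxy]oxane F4. Mg in THF converts it into the simple mono-Grignard reagent [11-(oxan-2-yloxy)undecyl]magnesium bromide F5. This (2.3 equiv) is coupled with dibromide 1 as the bis-electrophile (Li2CuCl4 5 mol%, THF, 0 °C to rt) to give 1,34-bis(oxan-2-yloxy)tetratriacontane F6. Acetal cleavage (TsOH, MeOH/THF, 50 °C) gives 5.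

## Further compounds

F1 | step 3 | 34-bromotetratriacontan-1-ol | OCCCCCCCCCCCCCCCCCCCCCCCCCCCCCCCCCCBr
F2 | step 3 | 34-bromotetratriacontanoic acid | OC(=O)CCCCCCCCCCCCCCCCCCCCCCCCCCCCCCCCCBr
F3 | step 2 | tetratriaconta-10,24-diyne-1,34-diol | OCCCCCCCCCC#CCCCCCCCCCCCCCC#CCCCCCCCCCO
F4 | step 1 | 2-[(11-bromoundecyl)oxy]oxane (racemic) | BrCCCCCCCCCCCOC1CCCCO1
F5 | step 1 | [11-(oxan-2-yloxy)undecyl]magnesium bromide (racemic) | Br[Mg]CCCCCCCCCCCOC1CCCCO1
F6 | step 1 | 1,34-bis(oxan-2-yloxy)tetratriacontane (mixture of acetal diastereomers) | C1CCOC(C1)OCCCCCCCCCCCCCCCCCCCCCCCCCCCCCCCCCCOC1CCCCO1
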